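**Retrosynthetic overview**

- The route rests on the 4-alkoxy-2-pyranone ring (O1, C2, C3, C4, C4a, C8a). Its C4 oxygen is the allylic ether oxygen to C1' and lies peri to the C5 methyl, so the ring is read as the enol ether of a 6-methylsalicylate ester carbonyl.
- Cutting O1–C2 and C3=C4 gives the side-chain 6-methylsalicylate 9 and ketenylidenetriphenylphosphorane 10; the C4–O–C1' ether is therefore made as an ordinary ester C–O bond.
- Ester 9 comes from chain alcohol 7 and acid 8 by Mitsunobu esterification. Alcohol 7 comes from oxocrotonate 1 by asymmetric allylboration (sets C4'), silylation, cross-metathesis with 5 and ester reduction.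
- The C6' hydroperoxide is added last by a singlet-oxygen ene reaction at C6'=C7', followed by desilylation.
- Ring order: the benzene ring is bought in 8; the pyranone ring is the only ring formed (step 6).

Key step: step 6

Remark: primed locants count the side chain from the ether CH2 (C1'). Nothing in the chain biases the face of C6' toward singlet oxygen, so the 6'S hydroperoxide (the 1,3-anti partner of the 4'S carbinol) is taken to be reached by separation of C6' epimers, not by induction.

**Route**

Step 1
Reactants: 1 ethyl (E)-3-methyl-4-oxobut-2-enoate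
Product: 3 ethyl (2E,4S)-4-hydroxy-3-methylhepta-2,6-dienoate, via diisopinocampheylborinate 2 (not isolated)
Conditions: (−)-Ipc2BOMe, allylMgBr (slightly less than 1 equiv per boron), Et2O, 0 °C to rt; then 1, −78 °C; then NaBO3·4H2O, THF/H2O, rt
Reagents that add atoms: allylmagnesium bromide, C=CC[Mg]Br (its allyl group is handed on by (−)-B-allyldiisopinocampheylborane made in the flask, C=CCB([C@@H]1C[C@@H]2C[C@H]([C@H]1C)C2(C)C)[C@@H]1C[C@@H]2C[C@H]([C@H]1C)C2(C)C)
Why: Brown asymmetric allylboration through a chair six-membered transition state, in which the isopinocampheyl groups of the (+)-α-pinene series steer the allyl group to the Si face of the aldehyde and so set 4S, while the conjugated ester is inert to the allylborane at −78 °C and the perborate work-up cleaves the borinate without attacking the enoate.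

Step 2
Reactants: 3 ethyl (2E,4S)-4-hydroxy-3-methylhepta-2,6-dienoate
Product: 4 ethyl (2E,4S)-4-[(tert-butyldimethylsilyl)oxy]-3-methylhepta-2,6-dienoate
Conditions: TBSCl, imidazole, DMF, rt
Reagents that add atoms: tert-butyldimethylsilyl chloride, CC(C)(C)[Si](C)(C)Cl
Why: Standard imidazole-promoted silylation of a secondary allylic alcohol, which masks the C4 oxygen so that the phenol is later the only free O–H and leaves the stereocentre untouched.

Step 3
Reactants: 4 ethyl (2E,4S)-4-[(tert-butyldimethylsilyl)oxy]-3-methylhepta-2,6-dienoate; 5 2-methylbut-2-ene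
Product: 6 ethyl (2E,4S)-4-[(tert-butyldimethylsilyl)oxy]-3,7-dimethylocta-2,6-dienoate
Conditions: second-generation Grubbs catalyst RuCl2(=CHPh)(PCy3)(H2IMes) (cat.), 5 in large excess as co-solvent, CH2Cl2, 35 °C
Reagents that add atoms: none
Why: Olefin cross-metathesis in which only the monosubstituted terminal alkene enters the catalytic cycle and is capped as the isopropylidene group by the excess of 5 with loss of propene, the hindered, electron-poor trisubstituted enoate alkene remaining a spectator.

Step 4
Reactants: 6 ethyl (2E,4S)-4-[(tert-butyldimethylsilyl)oxy]-3,7-dimethylocta-2,6-dienoate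
Product: 7 (2E,4S)-4-[(tert-butyldimethylsilyl)oxy]-3,7-dimethylocta-2,6-dien-1-ol
Conditions: iBu2AlH (2.5 equiv), CH2Cl2, −78 °C; aq. potassium sodium tartrate
Reagents that add atoms: none
Why: 1,2-Reduction of the conjugated ester by diisobutylaluminium hydride gives the primary allylic alcohol with the E-alkene, the silyl ether and the C4 centre unchanged.

Step 5
Reactants: 7 (2E,4S)-4-[(tert-butyldimethylsilyl)oxy]-3,7-dimethylocta-2,6-dien-1-ol; 8 2-hydroxy-6-methylbenzoic acid
Product: 9 (2E,4S)-4-[(tert-butyldimethylsilyl)oxy]-3,7-dimethylocta-2,6-dien-1-yl 2-hydroxy-6-methylbenzoate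
Conditions: PPh3, DIAD, THF, 0 °C to rt
Reagents that add atoms: none
Why: Mitsunobu esterification in which the carboxylic acid, far more acidic than the hydrogen-bonded phenol, is the pronucleophile and its carboxylate displaces the primary allylic alkoxyphosphonium group at C1' by SN2, so the crowded 2,6-disubstituted carboxyl carbon never has to be attacked and the phenol stays free.

Step 6
Reactants: 9 (2E,4S)-4-[(tert-butyldimethylsilyl)oxy]-3,7-dimethylocta-2,6-dien-1-yl 2-hydroxy-6-methylbenzoate; 10 ketenylidenetriphenylphosphorane
Product: 12 4-{[(2E,4S)-4-[(tert-butyldimethylsilyl)oxy]-3,7-dimethylocta-2,6-dien-1-yl]oxy}-5-methyl-2H-chromen-2-one, via aryl phosphoranylideneacetate 11 (not isolated)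
Conditions: 10 (1.2 equiv), toluene, 60 °C then 110 °C, argon
Reagents that add atoms: none
Why: The phenol O–H of 9 adds to the cumulated ylide 10 with oxygen bonding to the central carbon (O1–C2), giving the stabilised ester ylide 11; its ylide carbon then attacks the neighbouring ester carbonyl and the oxaphosphetane collapses with loss of Ph3PO to the C3=C4 bond, so that the ester alkoxy oxygen becomes the C4 ether oxygen. The closest known reaction type is the domino addition–intramolecular Wittig olefination of α-hydroxy esters and salicylate esters with ketenylidenetriphenylphosphorane, which gives tetronates and 4-alkoxycoumarins. The pyranone ring (O1, C2, C3, C4, C4a, C8a) closes in a 6-exo-trig mode at the ester C=O. No stereocentre is created, and C4' and the E-alkene lie away from the reacting atoms. The step needs chemoselectivity and O-over-C3 site selectivity: the silyl ether leaves the phenol as the only O–H, only the ortho ester is within reach of the ylide, the ortho methyl twists the ester out of the arene plane so that one face of its carbonyl is presented to the tethered ylide, and the C4–O bond already exists as the ester C–O bond so no C3-allyl isomer can arise by alkylation. The temperature is held at 110 °C so that the [3,3] shift of the 4-allyloxy product to C3, which would have to build a quaternary carbon, stays slow.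

Step 7
Reactants: 12 4-{[(2E,4S)-4-[(tert-butyldimethylsilyl)oxy]-3,7-dimethylocta-2,6-dien-1-yl]oxy}-5-methyl-2H-chromen-2-one
Product: 13 4-{[(2E,4S,6S)-4-[(tert-butyldimethylsilyl)oxy]-6-hydroperoxy-3,7-dimethylocta-2,7-dien-1-yl]oxy}-5-methyl-2H-chromen-2-one
Conditions: O2, tetraphenylporphyrin (cat.), CH2Cl2, visible light (>400 nm cut-off), 0 °C, stopped before full conversion; silica chromatography then normal-phase HPLC
Reagents that add atoms: dioxygen, O=O
Why: Schenck ene reaction of singlet oxygen at the electron-rich C6'=C7' alkene, where hydrogen abstraction from a methyl group should be favoured over abstraction from the C5' methylene next to the bulky silyloxy-bearing C4' and gives the C6' hydroperoxide with the C7'=CH2 alkene, while the C2'=C3' alkene is deactivated by its two allylic C–O bonds and the coumarin is not excited above 400 nm; the C6' centre forms without useful induction from remote C4', so the 6S epimer (the 1,3-anti isomer) is secured by separation from the 6R epimer and the tertiary C7' hydroperoxide.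

Step 8
Reactants: 13 4-{[(2E,4S,6S)-4-[(tert-butyldimethylsilyl)oxy]-6-hydroperoxy-3,7-dimethylocta-2,7-dien-1-yl]oxy}-5-methyl-2H-chromen-2-one
Product: 14 4-{[(2E,4S,6S)-6-hydroperoxy-4-hydroxy-3,7-dimethylocta-2,7-dien-1-yl]oxy}-5-methyl-2H-chromen-2-one
Conditions: HF·pyridine, excess pyridine, THF, 0 °C to rt
Reagents that add atoms: none
Why: Fluoride-driven Si–O cleavage under pyridine-buffered HF removes the silyl ether without the basic conditions that would dehydrate a secondary hydroperoxide to an enone (Kornblum–DeLaMare), and since no C–O bond at C4' or C6' is broken both S centres are kept.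

**Compound list**

1 | ethyl (E)-3-methyl-4-oxobut-2-enoate | CCOC(=O)/C=C(\C)C=O | starting material
2 | ethyl (2E,4S)-4-[(diisopinocampheylboranyl)oxy]-3-methylhepta-2,6-dienoate | CCOC(=O)/C=C(\C)[C@H](CC=C)OB([C@@H]1C[C@@H]2C[C@H]([C@H]1C)C2(C)C)[C@@H]1C[C@@H]2C[C@H]([C@H]1C)C2(C)C | intermediate
3 | ethyl (2E,4S)-4-hydroxy-3-methylhepta-2,6-dienoate | CCOC(=O)/C=C(\C)[C@@H](O)CC=C | intermediate
4 | ethyl (2E,4S)-4-[(tert-butyldimethylsilyl)oxy]-3-methylhepta-2,6-dienoate | CCOC(=O)/C=C(\C)[C@@H](O[Si](C)(C)C(C)(C)C)CC=C | intermediate
5 | 2-methylbut-2-ene | CC=C(C)C | starting material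
6 | ethyl (2E,4S)-4-[(tert-butyldimethylsilyl)oxy]-3,7-dimethylocta-2,6-dienoate | CCOC(=O)/C=C(\C)[C@@H](O[Si](C)(C)C(C)(C)C)CC=C(C)C | intermediate
7 | (2E,4S)-4-[(tert-butyldimethylsilyl)oxy]-3,7-dimethylocta-2,6-dien-1-ol | CC(C)=CC[C@H](O[Si](C)(C)C(C)(C)C)/C(C)=C/CO | intermediate
8 | 2-hydroxy-6-methylbenzoic acid | Cc1cccc(O)c1C(=O)O | starting material
9 | (2E,4S)-4-[(tert-butyldimethylsilyl)oxy]-3,7-dimethylocta-2,6-dien-1-yl 2-hydroxy-6-methylbenzoate | CC(C)=CC[C@H](O[Si](C)(C)C(C)(C)C)/C(C)=C/COC(=O)c1c(C)cccc1O | intermediate
10 | ketenylidenetriphenylphosphorane | O=C=C=P(c1ccccc1)(c1ccccc1)c1ccccc1 | starting material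
11 | (2E,4S)-4-[(tert-butyldimethylsilyl)oxy]-3,7-dimethylocta-2,6-dien-1-yl 2-methyl-6-{[(triphenylphosphoranylidene)acetyl]oxy}benzoate | CC(C)=CC[C@H](O[Si](C)(C)C(C)(C)C)/C(C)=C/COC(=O)c1c(C)cccc1OC(=O)C=P(c1ccccc1)(c1ccccc1)c1ccccc1 | intermediate
12 | 4-{[(2E,4S)-4-[(tert-butyldimethylsilyl)oxy]-3,7-dimethylocta-2,6-dien-1-yl]oxy}-5-methyl-2H-chromen-2-one | CC(C)=CC[C@H](O[Si](C)(C)C(C)(C)C)/C(C)=C/COc1cc(=O)oc2cccc(C)c12 | intermediate
13 | 4-{[(2E,4S,6S)-4-[(tert-butyldimethylsilyl)oxy]-6-hydroperoxy-3,7-dimethylocta-2,7-dien-1-yl]oxy}-5-methyl-2H-chromen-2-one | C=C(C)[C@H](C[C@H](O[Si](C)(C)C(C)(C)C)/C(C)=C/COc1cc(=O)oc2cccc(C)c12)OO | intermediate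
14 | 4-{[(2E,4S,6S)-6-hydroperoxy-4-hydroxy-3,7-dimethylocta-2,7-dien-1-yl]oxy}-5-methyl-2H-chromen-2-one | C=C(C)[C@H](C[C@H](O)/C(C)=C/COc1cc(=O)oc2cccc(C)c12)OO | target

**Step count**

Total steps: 8. Longest linear sequence: 8 steps (1 to 14).

**Steps most likely to fail**

Step 6. The ester ylide may close too slowly onto an ester carbonyl flanked by two ortho substituents. Heating long or hot enough for olefination could then let the 4-allyloxy product shift to C3 by [3,3] rearrangement, or let the ylide revert and decompose. The fallback makes the C4–O bond by etherification instead. It sets out from alcohol 7 and returns at 12. Commercial 1-(2-hydroxy-6-methylphenyl)ethan-1-one F1 is condensed with diethyl carbonate and NaH in toluene at reflux to give 4-hydroxy-5-methyl-2H-chromen-2-one F2. F2 is then coupled with 7 under Mitsunobu conditions (PPh3, DIAD, THF, 0 °C), which favour O-alkylation over C3-alkylation. Compound 12 should be obtained after removal of the isomeric 2-alkoxychromone, and the route continues with step 7.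

Step 7. Hydrogen abstraction may be spread over the methyl and C5' methylene positions and over both faces of C6'. Over-oxidation at the second alkene may also begin before conversion is useful, and free hydroperoxide isomers may streak or decay on silica. The wanted isomer would then be a minor, poorly purified part of the mixture. The fallback separates the isomers as protected peroxides. It sets out from 12 and returns at 13. The crude photo-oxygenation mixture is treated with 2-methoxypropene and catalytic pyridinium p-toluenesulfonate in CH2Cl2 at 0 °C. The stable perketal 4-{[(2E,4S,6S)-4-[(tert-butyldimethylsilyl)oxy]-6-[(2-methoxypropan-2-yl)peroxy]-3,7-dimethylocta-2,7-dien-1-yl]oxy}-5-methyl-2H-chromen-2-one F3 is isolated by chromatography. Brief treatment with AcOH/THF/H2O at rt then releases 13, which goes on to step 8.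

Step 8. The hydroperoxide may be lost during desilylation through acid-promoted Hock-type cleavage or allylic transposition, or the hindered secondary silyl ether may cleave incompletely under conditions mild enough for the peroxide. The fallback reverses the order of the last two operations so that no desilylating agent meets the peroxide. It sets out from 12 and returns at 14. Compound 12 is desilylated with HF·pyridine in THF to give 4-{[(2E,4S)-4-hydroxy-3,7-dimethylocta-2,6-dien-1-yl]oxy}-5-methyl-2H-chromen-2-one F4. F4 is photo-oxygenated under the conditions of step 7, and 14 is isolated directly by HPLC from its C6' epimer and regioisomers.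

**Further compounds**

F1 | step 6 | 1-(2-hydroxy-6-methylphenyl)ethan-1-one | CC(=O)c1c(C)cccc1O
F2 | step 6 | 4-hydroxy-5-methyl-2H-chromen-2-one | Cc1cccc2oc(=O)cc(O)c12
F3 | step 7 | 4-{[(2E,4S,6S)-4-[(tert-butyldimethylsilyl)oxy]-6-[(2-methoxypropan-2-yl)peroxy]-3,7-dimethylocta-2,7-dien-1-yl]oxy}-5-methyl-2H-chromen-2-one | C=C(C)[C@H](C[C@H](O[Si](C)(C)C(C)(C)C)/C(C)=C/COc1cc(=O)oc2cccc(C)c12)OOC(C)(C)OC
F4 | step 8 | 4-{[(2E,4S)-4-hydroxy-3,7-dimethylocta-2,6-dien-1-yl]oxy}-5-methyl-2H-chromen-2-one | CC(C)=CC[C@H](O)/C(C)=C/COc1cc(=O)oc2cccc(C)c12
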